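The 4 questions below come down to one quantity, and you can read it from the earlier runs.

| flask | starting material | coupling partner | remark | time |
|---|---|---|---|---|
| elm | 0.0050 M | 1 equiv | run made earlier |  |
| cedar | 0.0034 M | 1 equiv | run made earlier |  |
| oak | 0.0075 M | 1 equiv | run made earlier |  |
| birch | 0.0050 M | 1.5 equiv | run made earlier |  |
| north | 0.0050 M | 1.00 equiv | everything together at the start | 2.5 min |
| south-east | 0.0050 M (fed, over 1.0 min) | 1.00 equiv | all else is in the flask from the start; the feed brings no volume worth counting | 2.5 min |
| north-west | 0.0050 M | 1.00 equiv (fed, over 1.0 min) | all else is in the flask from the start; the feed brings no volume worth counting | 2.5 min |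

| run | time / min | side product / % | target / % |
|---|---|---|---|
| elm | 0.200 | 8.8 | 65.2 |
| elm | 0.500 | 29.6 | 64.5 |
| elm | 1.00 | 51.5 | 46.2 |
| elm | 2.50 | 75.1 | 24.2 |
| cedar | 0.417 | 16.6 | 72.1 |
| cedar | 1.00 | 40.4 | 55.9 |
| cedar | 2.00 | 60.2 | 38.0 |
| cedar | 3.00 | 70.7 | 29.0 |
| oak | 0.417 | 34.8 | 60.3 |
| oak | 1.00 | 61.8 | 35.5 |
| oak | 2.00 | 77.4 | 20.8 |
| oak | 3.00 | 84.2 | 14.9 |
| birch | 0.417 | 30.3 | 69.5 |
| birch | 1.00 | 55.9 | 44.3 |
| birch | 2.00 | 71.5 | 27.2 |
| birch | 3.00 | 80.9 | 19.1 |

(standard deviation of a reading: 0.5 percentage points)

- steps that have been proposed: starting material + coupling partner -> intermediate + released group; intermediate -> target; target + released group -> side product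

- the flask that comes out highest in amount of side product, in percent of the starting material charged; "all alike" if 1.5 percentage points covers them all (north / south-east / north-west / all alike)
- amount of side product at the end, in percent of the starting material charged, north
- amount of side product at the end, in percent of the starting material charged, south-east
- amount of side product at the end, in percent of the starting material charged, north-west

North repeats the elm recipe, so I take its answer from the elm reading at 2.50 min: 75.1 %. For the two fed flasks, let T be target as a fraction of the charge. Each target came through the intermediate with its released group set free, and the last step takes one of each, so the two fractions stay about equal. Loss of target then goes as T squared, and the reciprocal of T climbs in a straight line. Its rise per minute between the last two elm readings is 1.31 min⁻¹; call this the reciprocal clock. Oak gives 1.95 min⁻¹, close to the elm clock scaled by charge, 1.97 min⁻¹. Run the elm line back to the whole charge as target and it lands at 0.112 min, the induction period.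

During a feed, T climbs roughly straight from nothing to its end value, and the mean of T squared is then a third of that value squared. Charge in minus clock loss gives an end value of 0.752; squaring the mean instead would give 0.794. Running the clock from there to 2.5 min gives T of 0.303. Counting all that is not target as side product gives 69.7 %, a figure that runs high by whatever starting material and intermediate still stand in the fed flask. Elm's last readings leave 0.700 % for such a rest, but that carries the scatter of both readings and comes from an unfed flask, so I do not subtract it. The weak link is that target trails the feed by the induction period, which shortens the free run: T becomes 0.318 and side product 68.2 %. The first step holds one of each partner, so this reckoning serves both south-east and north-west.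

The forecast names north highest, with 75.1 %, 69.5 % and 69 % for north, south-east and north-west, the fed values above mine, and holds that “Step 1 is symmetric in its two partners”.

The flasks give 74.7 % in north, 67.6 % in south-east and 67.6 % in north-west, so north stands highest, against my 68.2 % for the fed pair. At 1.00 min, the end of its feed, south-east held 13.3 % starting material and 5.41 % intermediate beside 58.5 % target.

    starting material + coupling partner → intermediate + released group (k = 120 M⁻¹ s⁻¹)
    intermediate → target (k = 0.220 s⁻¹)
    target + released group → side product (k = 4.70 M⁻¹ s⁻¹)

From 1.25 min to 2.50 min the reciprocal of target in south-east climbs 1.20 min⁻¹, slower than the elm clock. Scaled to 0.0085 M, the clock becomes 2.23 min⁻¹ for a neighbour of north, which puts target at 15.8 %; that flask holds 15.6 %.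

The data stem from a simulated flask with made-up constants.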